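## Retrosynthetic overview

1. Target 31 ⇐ 30 (acid hydrolysis of silyl ether and dioxolane) ⇐ 26 + acid 29 (C8 ester) ⇐ 25 (N–O cleavage) ⇐ 24 (C9 acetylation).
2. 24 ⇐ 22 by closing the C9–C10 bond of the ten-membered ring B (chromium-mediated addition of the C10 alkenyl iodide to the C9 aldehyde). The enabling feature is that carbinol carbon C9 sits directly on sp2 carbon C10 of the trisubstituted C1=C10 alkene of ring B (an alkenyl carbinol), while the Z-iodoalkene, the E-C4=C5 alkene and the trans-fused γ-lactone ring A fold the chain so that C9 and C10 meet.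
3. 22 ⇐ 21 (enamine-catalysed α-oxyamination sets C8) ⇐ 14 (one-carbon homologation to C9, α-methylenation at C11).
4. 14 ⇐ 11 + 8 (Evans syn-aldol sets C6 and C7, lactonisation closes ring A); 8 ⇐ geranyl acetate 1; 11 ⇐ 9 + 10.
5. Ring order: ring A (γ-lactone) in step 8, then ring B (carbocycle) in step 15.

Key step: step 15

Remark: locants follow germacrane numbering (ring B = C1–C10; ring A = C6, C7, C11, C12 and the ring oxygen; C13 exocyclic methylene, C14 on C10, C15 methyl on C4). Because C14 carries oxygen, the ring-cis C1=C10 alkene is E by the sequence rules in 24–31, while its iodoalkene precursor is Z. Compounds 1, 9, 10 and 27 are taken as commercial.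

## Route

Step 1
Reactants: 1 geranyl acetate
Product: 3 (2E)-3-methyl-6-oxohex-2-en-1-yl acetate, via ozonide 2 (not isolated)
Conditions: O3 (1.0 equiv), CH2Cl2, −78 °C; then Me2S, −78 °C → rt
Reagents that add atoms: ozone, [O-][O+]=O
Why: Ozonolysis with reductive work-up, in which the electron-rich isopropylidene alkene reacts far faster than the alkene deactivated by the allylic acetate, so one equivalent of ozone should cleave only the former and leave the E-alkene that becomes C4=C5.

Step 2
Reactants: 3 (2E)-3-methyl-6-oxohex-2-en-1-yl acetate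
Product: 4 (2E,6E)-3-methyl-8-oxoocta-2,6-dien-1-yl acetate
Conditions: Ph3P=CHCHO, toluene, 80 °C
Reagents that add atoms: (triphenylphosphoranylidene)acetaldehyde, O=CC=P(c1ccccc1)(c1ccccc1)c1ccccc1
Why: Wittig olefination with a stabilised formyl ylide, which should give the E-enal and brings in C10 and C14.

Step 3
Reactants: 4 (2E,6E)-3-methyl-8-oxoocta-2,6-dien-1-yl acetate
Product: 5 (2E,6Z)-7-iodo-3-methyl-8-oxoocta-2,6-dien-1-yl acetate
Conditions: I2, K2CO3, DMAP (20 mol %), THF/H2O (1:1), rt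
Reagents that add atoms: iodine, II
Why: α-Iodination of the enal by a Morita–Baylis–Hillman-type sequence (DMAP conjugate addition, iodination of the enolate, E1cB loss of DMAP), which places iodine on C10 and should give the thermodynamically preferred Z-isomer with iodine cis to the chain, the geometry needed later for the ring-cis C1=C10 alkene.

Step 4
Reactants: 5 (2E,6Z)-7-iodo-3-methyl-8-oxoocta-2,6-dien-1-yl acetate
Product: 6 (2E,6Z)-7-(1,3-dioxolan-2-yl)-7-iodo-3-methylhepta-2,6-dien-1-yl acetate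
Conditions: HOCH2CH2OH, PPTS (cat.), benzene, reflux (Dean–Stark)
Reagents that add atoms: ethane-1,2-diol, OCCO
Why: Acid-catalysed acetalisation with azeotropic removal of water masks C14 at the aldehyde oxidation level as a dioxolane that the electron-withdrawing iodine makes robust, so no redox adjustment is needed at the end.

Step 5
Reactants: 6 (2E,6Z)-7-(1,3-dioxolan-2-yl)-7-iodo-3-methylhepta-2,6-dien-1-yl acetate
Product: 7 (2E,6Z)-7-(1,3-dioxolan-2-yl)-7-iodo-3-methylhepta-2,6-dien-1-ol
Conditions: K2CO3 (cat.), MeOH, 0 °C → rt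
Reagents that add atoms: none
Why: Base-catalysed transesterification (methanolysis) should free the allylic alcohol at C6 without touching the acetal or the iodoalkene.

Step 6
Reactants: 7 (2E,6Z)-7-(1,3-dioxolan-2-yl)-7-iodo-3-methylhepta-2,6-dien-1-ol
Product: 8 (2E,6Z)-7-(1,3-dioxolan-2-yl)-7-iodo-3-methylhepta-2,6-dienal
Conditions: MnO2, CH2Cl2, rt
Reagents that add atoms: none
Why: MnO2 oxidation is selective for allylic alcohols and should give the E-enal (C6 aldehyde) without isomerising either alkene.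

Step 7
Reactants: 9 (4S)-4-benzyl-1,3-oxazolidin-2-one; 10 methyl 4-chloro-4-oxobutanoate
Product: 11 methyl 4-[(4S)-4-benzyl-2-oxo-1,3-oxazolidin-3-yl]-4-oxobutanoate
Conditions: n-BuLi, THF, −78 °C; then 10, −78 → 0 °C
Reagents that add atoms: none
Why: N-Acylation of the lithiated oxazolidinone by the acid chloride, which reacts much faster than the methyl ester.

Step 8
Reactants: 11 methyl 4-[(4S)-4-benzyl-2-oxo-1,3-oxazolidin-3-yl]-4-oxobutanoate; 8 (2E,6Z)-7-(1,3-dioxolan-2-yl)-7-iodo-3-methylhepta-2,6-dienal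
Product: 14 (4S)-4-benzyl-3-{[(2R,3S)-2-[(1E,5Z)-6-(1,3-dioxolan-2-yl)-6-iodo-2-methylhexa-1,5-dien-1-yl]-5-oxooxolan-3-yl]carbonyl}-1,3-oxazolidin-2-one, via Z-boron enolate 12 (not isolated), via syn-aldol hydroxy ester 13 (not isolated)
Conditions: Bu2BOTf, i-Pr2NEt, CH2Cl2, −78 → 0 °C; 8, −78 → 0 °C; pH 7 buffer, MeOH, H2O2, 0 °C; then PPTS (cat.), CH2Cl2, rt
Reagents that add atoms: none
Why: Evans syn-aldol reaction followed by lactonisation, in which the Z-boron enolate 12 reacts through a Zimmerman–Traxler chair on the face away from the auxiliary benzyl group to set C6 (R) and C7 (S), and the C6 hydroxyl of 13 then closes the five-membered lactone on the methyl ester (5-exo-trig), the syn-aldol relationship translating into the trans-disubstituted ring A.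

Step 9
Reactants: 14 lactone imide
Product: 15 (4R,5R)-5-[(1E,5Z)-6-(1,3-dioxolan-2-yl)-6-iodo-2-methylhexa-1,5-dien-1-yl]-4-(hydroxymethyl)oxolan-2-one
Conditions: NaBH4, THF/H2O (4:1), 0 °C
Reagents that add atoms: none
Why: Reductive cleavage of the N-acyloxazolidinone with borohydride, whose exocyclic imide carbonyl is far more electrophilic than the lactone carbonyl, should give the primary alcohol at C8 and return the auxiliary.

Step 10
Reactants: 15 hydroxymethyl lactone
Product: 16 (2R,3S)-2-[(1E,5Z)-6-(1,3-dioxolan-2-yl)-6-iodo-2-methylhexa-1,5-dien-1-yl]-5-oxooxolane-3-carbaldehyde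
Conditions: Dess–Martin periodinane, CH2Cl2, 0 °C → rt
Reagents that add atoms: none
Why: Dess–Martin oxidation under neutral conditions should give the aldehyde without epimerising C7 or opening the β-acyloxy aldehyde by elimination.

Step 11
Reactants: 16 lactone aldehyde
Product: 17 (4R,5S)-5-[(1E,5Z)-6-(1,3-dioxolan-2-yl)-6-iodo-2-methylhexa-1,5-dien-1-yl]-4-(2-methoxyethenyl)oxolan-2-one (E/Z mixture at the enol ether)
Conditions: MeOCH2PPh3Cl, KHMDS, THF, −78 → 0 °C
Reagents that add atoms: (methoxymethyl)triphenylphosphonium chloride, COC[P+](c1ccccc1)(c1ccccc1)c1ccccc1.[Cl-]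
Why: Wittig methoxymethylenation adds C9 as a one-carbon homologation, the nucleophilic ylide adding to the aldehyde at low temperature faster than it enolises it, and the enol ether geometry is of no consequence.

Step 12
Reactants: 17 enol ether lactone
Product: 20 (4S,5R)-5-[(1E,5Z)-6-(1,3-dioxolan-2-yl)-6-iodo-2-methylhexa-1,5-dien-1-yl]-4-(2-methoxyethenyl)-3-methylideneoxolan-2-one, via Mannich base 18 (not isolated), via trimethylammonium iodide 19 (not isolated)
Conditions: LDA, THF, −78 °C; CH2=NMe2+ I−, −78 °C → rt; then MeI, MeOH, rt; then NaHCO3 (aq), CH2Cl2, rt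
Reagents that add atoms: N,N-dimethylmethyleneiminium iodide (Eschenmoser's salt), C=[N+](C)C.[I-]
Why: Mannich alkylation of the lactone enolate with Eschenmoser's salt, quaternisation and E1cB loss of trimethylamine (Eschenmoser methylenation) should install the exocyclic C11=C13 alkene, since deprotonation can occur only at C11 and the transient centre there is lost again in the elimination.

Step 13
Reactants: 20 α-methylene lactone enol ether
Product: 21 2-[(2R,3S)-2-[(1E,5Z)-6-(1,3-dioxolan-2-yl)-6-iodo-2-methylhexa-1,5-dien-1-yl]-4-methylidene-5-oxooxolan-3-yl]acetaldehyde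
Conditions: Hg(OAc)2, THF/H2O (10:1), 0 °C; then KI (aq)
Reagents that add atoms: water, O
Why: Hg(OAc)2-promoted hydrolysis of the enol ether (oxymercuration, loss of methanol, protodemercuration on iodide treatment) runs at near-neutral pH, so the dioxolane should survive while the homologous aldehyde with C8 as a methylene group is freed.

Step 14
Reactants: 21 lactone acetaldehyde
Product: 22 (2S)-2-[(2R,3S)-2-[(1E,5Z)-6-(1,3-dioxolan-2-yl)-6-iodo-2-methylhexa-1,5-dien-1-yl]-4-methylidene-5-oxooxolan-3-yl]-2-[(2,2,6,6-tetramethylpiperidin-1-yl)oxy]acetaldehyde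
Conditions: TEMPO, (5S)-5-benzyl-2,2,3-trimethylimidazolidin-4-one·TFA (20 mol %), CuCl2·2H2O (10 mol %), air, acetone, −10 °C
Reagents that add atoms: TEMPO, CC1(C)CCCC(C)(C)N1[O]
Why: Enamine-catalysed α-oxyamination of the aldehyde, in which the benzyl group of the (5S)-imidazolidinone shields one face of the catalyst-bound aldehyde so that copper-activated TEMPO should enter from the open face and set C8 (S) under catalyst control, delivering the C8 oxygen already protected as an alkoxyamine that tolerates the next step.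

Step 15
Reactants: 22 α-aminoxy aldehyde with Z-iodoalkene
Product: 24 14,14-ethylenedioxy-9α-hydroxy-8β-[(2,2,6,6-tetramethylpiperidin-1-yl)oxy]germacra-1(10),4,11(13)-trien-12,6α-olide (ring-cis C1=C10; 4E), via alkenylchromium dichloride 23 (not isolated)
Conditions: CrCl2 (15 equiv), NiCl2 (2 mol % of CrCl2), DMSO/THF, rt, 22 added over 12 h (final 2 mM)
Reagents that add atoms: none
Why: Nozaki–Hiyama–Kishi reaction: zerovalent nickel, formed in situ from NiCl2 and CrCl2, inserts into the C10–I bond and hands the alkenyl group to trivalent chromium with retention of the Z-geometry, giving 23, which adds to the C9 aldehyde. The closest known reaction type is the intramolecular alkenyl iodide–aldehyde coupling used to close nine- to twelve-membered carbocycles. Ring B is closed in a 10-exo-trig mode by the C9–C10 bond, with the carbonyl oxygen outside the new ring. The new C9 stereocentre is controlled by the adjacent C8 centre inside the cyclic transition state: with the bulky C8–O bond antiperiplanar to the forming bond and C7 of necessity gauche to C10, the chromium-bound carbonyl oxygen should lie in the open sector next to H-8 and not against C7, which exposes the Si face and leads to the 9S (9α) carbinol with H-8 and H-9 anti. The step needs ring closure to outrun intermolecular coupling, addition at the aldehyde only and retention of alkene geometry: the Z-iodoalkene, the E-C4=C5 alkene and the trans-fused lactone are three rigid turn elements that hold C10 near C9, slow addition at high dilution suppresses oligomers, and alkenylchromium reagents do not attack the lactone, the enoate or the acetal.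

Step 16
Reactants: 24 macrocyclic carbinol
Product: 25 9α-acetoxy-14,14-ethylenedioxy-8β-[(2,2,6,6-tetramethylpiperidin-1-yl)oxy]germacra-1(10),4,11(13)-trien-12,6α-olide
Conditions: Ac2O, DMAP (cat.), pyridine, CH2Cl2, 0 °C → rt
Reagents that add atoms: acetic anhydride, CC(=O)OC(C)=O
Why: DMAP-catalysed acylation of the secondary allylic alcohol with retention installs the C9 acetate while C8 is still blocked, which fixes the placement of the two different ester groups.

Step 17
Reactants: 25 C9 acetate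
Product: 26 9α-acetoxy-14,14-ethylenedioxy-8β-hydroxygermacra-1(10),4,11(13)-trien-12,6α-olide
Conditions: Zn dust, AcOH/THF (1:1), 45 °C
Reagents that add atoms: none
Why: Reductive cleavage of the N–O bond of the alkoxyamine by zinc in acetic acid should free the C8 hydroxyl, and with C14 still masked as the acetal there is no conjugated carbonyl through which zinc could remove the allylic C9 acetate.

Step 18
Reactants: 27 ethyl 2-(hydroxymethyl)prop-2-enoate
Product: 28 ethyl 2-({[tert-butyl(dimethyl)silyl]oxy}methyl)prop-2-enoate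
Conditions: TBSCl, imidazole, DMF, 0 °C → rt
Reagents that add atoms: tert-butyldimethylsilyl chloride, CC(C)(C)[Si](C)(C)Cl
Why: Imidazole-promoted silylation of the primary alcohol protects the side-chain hydroxyl for the later esterification.

Step 19
Reactants: 28 ethyl 2-({[tert-butyl(dimethyl)silyl]oxy}methyl)prop-2-enoate
Product: 29 2-({[tert-butyl(dimethyl)silyl]oxy}methyl)prop-2-enoic acid
Conditions: LiOH·H2O, THF/H2O, 0 °C; then 1 M HCl to pH 3
Reagents that add atoms: lithium hydroxide, [Li+].[OH-]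
Why: Saponification of the ethyl ester at low temperature, where hydroxide attacks the ester carbonyl faster than it adds to the 2-substituted acrylate, should give the free acid with the silyl ether intact.

Step 20
Reactants: 26 C8 alcohol; 29 2-({[tert-butyl(dimethyl)silyl]oxy}methyl)prop-2-enoic acid
Product: 30 9α-acetoxy-8β-{[2-({[tert-butyl(dimethyl)silyl]oxy}methyl)prop-2-enoyl]oxy}-14,14-ethylenedioxygermacra-1(10),4,11(13)-trien-12,6α-olide
Conditions: DCC, DMAP (cat.), CH2Cl2, 0 °C → rt
Reagents that add atoms: none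
Why: Steglich esterification (carbodiimide activation, DMAP acyl transfer) acylates the only free hydroxyl, at C8, with retention of configuration.

Step 21
Reactants: 30 protected target
Product: 31 9α-acetoxy-8β-{[2-(hydroxymethyl)prop-2-enoyl]oxy}-14-oxogermacra-1(10),4,11(13)-trien-12,6α-olide (CNP0177123.1)
Conditions: AcOH/THF/H2O (3:1:1), rt → 35 °C
Reagents that add atoms: water, O
Why: Mild aqueous acid should hydrolyse the primary silyl ether and the allylic dioxolane in one operation, unmasking the side-chain alcohol and the C14 enal while the acetate, the acrylate and the α-methylene lactone survive.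

## Compound list

1 | geranyl acetate, (2E)-3,7-dimethylocta-2,6-dien-1-yl acetate | CC(C)=CCC/C(C)=C/COC(C)=O | starting material
2 | ozonide, (2E)-5-(5,5-dimethyl-1,2,4-trioxolan-3-yl)-3-methylpent-2-en-1-yl acetate | CC1(C)OOC(CC/C(C)=C/COC(C)=O)O1 | intermediate
3 | (2E)-3-methyl-6-oxohex-2-en-1-yl acetate | O=CCC/C(C)=C/COC(C)=O | intermediate
4 | (2E,6E)-3-methyl-8-oxoocta-2,6-dien-1-yl acetate | O=C/C=C/CC/C(C)=C/COC(C)=O | intermediate
5 | (2E,6Z)-7-iodo-3-methyl-8-oxoocta-2,6-dien-1-yl acetate | O=C/C(I)=C/CC/C(C)=C/COC(C)=O | intermediate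
6 | (2E,6Z)-7-(1,3-dioxolan-2-yl)-7-iodo-3-methylhepta-2,6-dien-1-yl acetate | CC(=O)OC/C=C(\C)CC/C=C(\I)C1OCCO1 | intermediate
7 | (2E,6Z)-7-(1,3-dioxolan-2-yl)-7-iodo-3-methylhepta-2,6-dien-1-ol | OC/C=C(\C)CC/C=C(\I)C1OCCO1 | intermediate
8 | (2E,6Z)-7-(1,3-dioxolan-2-yl)-7-iodo-3-methylhepta-2,6-dienal | O=C/C=C(\C)CC/C=C(\I)C1OCCO1 | intermediate
9 | (4S)-4-benzyl-1,3-oxazolidin-2-one | O=C1N[C@@H](Cc2ccccc2)CO1 | starting material
10 | methyl 4-chloro-4-oxobutanoate | COC(=O)CCC(Cl)=O | starting material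
11 | methyl 4-[(4S)-4-benzyl-2-oxo-1,3-oxazolidin-3-yl]-4-oxobutanoate | COC(=O)CCC(=O)N1[C@@H](Cc2ccccc2)COC1=O | intermediate
12 | dibutylboron Z-enolate of 11 | COC(=O)C/C=C(\OB(CCCC)CCCC)N1[C@@H](Cc2ccccc2)COC1=O | intermediate
13 | methyl (3S,4R,5E,9Z)-3-{[(4S)-4-benzyl-2-oxo-1,3-oxazolidin-3-yl]carbonyl}-10-(1,3-dioxolan-2-yl)-4-hydroxy-10-iodo-6-methyldeca-5,9-dienoate | COC(=O)C[C@H](C(=O)N1[C@@H](Cc2ccccc2)COC1=O)[C@H](O)/C=C(\C)CC/C=C(\I)C3OCCO3 | intermediate
14 | (4S)-4-benzyl-3-{[(2R,3S)-2-[(1E,5Z)-6-(1,3-dioxolan-2-yl)-6-iodo-2-methylhexa-1,5-dien-1-yl]-5-oxooxolan-3-yl]carbonyl}-1,3-oxazolidin-2-one | O=C(N1[C@@H](Cc2ccccc2)COC1=O)[C@H]3CC(=O)O[C@@H]3/C=C(\C)CC/C=C(\I)C4OCCO4 | intermediate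
15 | (4R,5R)-5-[(1E,5Z)-6-(1,3-dioxolan-2-yl)-6-iodo-2-methylhexa-1,5-dien-1-yl]-4-(hydroxymethyl)oxolan-2-one | OC[C@H]1CC(=O)O[C@@H]1/C=C(\C)CC/C=C(\I)C2OCCO2 | intermediate
16 | (2R,3S)-2-[(1E,5Z)-6-(1,3-dioxolan-2-yl)-6-iodo-2-methylhexa-1,5-dien-1-yl]-5-oxooxolane-3-carbaldehyde | O=C[C@H]1CC(=O)O[C@@H]1/C=C(\C)CC/C=C(\I)C2OCCO2 | intermediate
17 | (4R,5S)-5-[(1E,5Z)-6-(1,3-dioxolan-2-yl)-6-iodo-2-methylhexa-1,5-dien-1-yl]-4-(2-methoxyethenyl)oxolan-2-one, E/Z mixture at the enol ether | COC=C[C@H]1CC(=O)O[C@@H]1/C=C(\C)CC/C=C(\I)C2OCCO2 | intermediate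
18 | Mannich base, 3-[(dimethylamino)methyl] derivative of 17, epimers at the lactone α-carbon | COC=C[C@H]1C(CN(C)C)C(=O)O[C@@H]1/C=C(\C)CC/C=C(\I)C2OCCO2 | intermediate
19 | trimethylammonium iodide of 18 | COC=C[C@H]1C(C[N+](C)(C)C)C(=O)O[C@@H]1/C=C(\C)CC/C=C(\I)C2OCCO2.[I-] | intermediate
20 | (4S,5R)-5-[(1E,5Z)-6-(1,3-dioxolan-2-yl)-6-iodo-2-methylhexa-1,5-dien-1-yl]-4-(2-methoxyethenyl)-3-methylideneoxolan-2-one | COC=C[C@H]1C(=C)C(=O)O[C@@H]1/C=C(\C)CC/C=C(\I)C2OCCO2 | intermediate
21 | 2-[(2R,3S)-2-[(1E,5Z)-6-(1,3-dioxolan-2-yl)-6-iodo-2-methylhexa-1,5-dien-1-yl]-4-methylidene-5-oxooxolan-3-yl]acetaldehyde | O=CC[C@H]1C(=C)C(=O)O[C@@H]1/C=C(\C)CC/C=C(\I)C2OCCO2 | intermediate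
22 | (2S)-2-[(2R,3S)-2-[(1E,5Z)-6-(1,3-dioxolan-2-yl)-6-iodo-2-methylhexa-1,5-dien-1-yl]-4-methylidene-5-oxooxolan-3-yl]-2-[(2,2,6,6-tetramethylpiperidin-1-yl)oxy]acetaldehyde | O=C[C@@H](ON1C(C)(C)CCCC1(C)C)[C@H]2C(=C)C(=O)O[C@@H]2/C=C(\C)CC/C=C(\I)C3OCCO3 | intermediate
23 | alkenylchromium dichloride from 22 (chromium in place of iodine, geometry retained) | O=C[C@@H](ON1C(C)(C)CCCC1(C)C)[C@H]2C(=C)C(=O)O[C@@H]2/C=C(\C)CC/C=C(\[Cr](Cl)Cl)C3OCCO3 | intermediate
24 | 14,14-ethylenedioxy-9α-hydroxy-8β-[(2,2,6,6-tetramethylpiperidin-1-yl)oxy]germacra-1(10),4,11(13)-trien-12,6α-olide (6R,7S,8S,9S; ring-cis C1=C10; 4E) | CC1(C)CCCC(C)(C)N1O[C@H]2[C@H]3C(=C)C(=O)O[C@@H]3/C=C(\C)CC/C=C(/C4OCCO4)[C@@H]2O | intermediate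
25 | 9α-acetoxy-14,14-ethylenedioxy-8β-[(2,2,6,6-tetramethylpiperidin-1-yl)oxy]germacra-1(10),4,11(13)-trien-12,6α-olide | CC1(C)CCCC(C)(C)N1O[C@H]2[C@H]3C(=C)C(=O)O[C@@H]3/C=C(\C)CC/C=C(/C4OCCO4)[C@@H]2OC(C)=O | intermediate
26 | 9α-acetoxy-14,14-ethylenedioxy-8β-hydroxygermacra-1(10),4,11(13)-trien-12,6α-olide | O[C@H]1[C@H]2C(=C)C(=O)O[C@@H]2/C=C(\C)CC/C=C(/C3OCCO3)[C@@H]1OC(C)=O | intermediate
27 | ethyl 2-(hydroxymethyl)prop-2-enoate | C=C(CO)C(=O)OCC | starting material
28 | ethyl 2-({[tert-butyl(dimethyl)silyl]oxy}methyl)prop-2-enoate | C=C(CO[Si](C)(C)C(C)(C)C)C(=O)OCC | intermediate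
29 | 2-({[tert-butyl(dimethyl)silyl]oxy}methyl)prop-2-enoic acid | C=C(CO[Si](C)(C)C(C)(C)C)C(=O)O | intermediate
30 | 9α-acetoxy-8β-{[2-({[tert-butyl(dimethyl)silyl]oxy}methyl)prop-2-enoyl]oxy}-14,14-ethylenedioxygermacra-1(10),4,11(13)-trien-12,6α-olide | C=C(CO[Si](C)(C)C(C)(C)C)C(=O)O[C@H]1[C@H]2C(=C)C(=O)O[C@@H]2/C=C(\C)CC/C=C(/C3OCCO3)[C@@H]1OC(C)=O | intermediate
31 | CNP0177123.1, 9α-acetoxy-8β-{[2-(hydroxymethyl)prop-2-enoyl]oxy}-14-oxogermacra-1(10),4,11(13)-trien-12,6α-olide (6R,7S,8S,9S) | C=C(CO)C(=O)O[C@H]1[C@H]2C(=C)C(=O)O[C@@H]2/C=C(\C)CC/C=C(/C=O)[C@@H]1OC(C)=O | target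

## Step count and risks

Total step count: 21. Longest linear sequence: 18 steps (1–6, 8–17, 20, 21).

Steps most likely to fail:

1. Step 15 (ring closure). In an open chain the Felkin–Anh preference at an α-alkoxy aldehyde would favour the other face of C9, so the facial selectivity rests entirely on the ring-closing geometry and may be poor or reversed; intermolecular coupling also competes if cyclisation is slow.

2. Step 14 (α-oxyamination). The C7 substituents are expected to bias the catalyst-bound aldehyde toward the opposite face (mismatched double stereodifferentiation), and the secondary amine can be held up by reversible conjugate addition to the exocyclic enoate, so C8 selectivity or turnover may be poor. Fallback (hydrogen-bond-directed proline catalysis and a silyl ether in place of the alkoxyamine): setting out from 21, D-proline (20 mol %) and nitrosobenzene in DMSO, then NaBH4 in the same pot, should give the anilinooxy alcohol F1. Zn/AcOH cleaves its N–O bond to the diol F2, and TESOTf/2,6-lutidine gives the bis(triethylsilyl) ether F3. Swern conditions oxidise the primary silyl ether selectively to the α-silyloxy aldehyde F4. The CrCl2/NiCl2 ring closure then gives the macrocyclic carbinol F5, Ac2O/DMAP gives its acetate F6, and HF·pyridine removes the triethylsilyl group to come back to the route at 26.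

3. Step 9 (reductive removal of the auxiliary). Borohydride may also attack the γ-lactone, the new primary alkoxide can take over the lactone carbonyl (acyl migration to the isomeric lactone), and base can trigger β-elimination of the lactone oxygen. Fallback (hydrolysis, acyl chloride and hydride instead of direct reduction): setting out from 14, LiOH/H2O2 (THF/H2O, 0 °C) gives the carboxylic acid F7 with recovery of 9. (COCl)2 with catalytic DMF gives the acid chloride F8. LiAlH(Ot-Bu)3 (THF, −78 °C) reduces it directly to the aldehyde and comes back to the route at 16, so the free alcohol 15 is bypassed.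

Further compounds
F1 | step 14 | anilinooxy alcohol, (2S)-2-(anilinooxy)-2-(lactone)ethanol derived from 21 | OC[C@@H](ONc1ccccc1)[C@H]2C(=C)C(=O)O[C@@H]2/C=C(\C)CC/C=C(\I)C3OCCO3
F2 | step 14 | diol, (4R,5R)-4-[(1S)-1,2-dihydroxyethyl]-5-[(1E,5Z)-6-(1,3-dioxolan-2-yl)-6-iodo-2-methylhexa-1,5-dien-1-yl]-3-methylideneoxolan-2-one | OC[C@@H](O)[C@H]1C(=C)C(=O)O[C@@H]1/C=C(\C)CC/C=C(\I)C2OCCO2
F3 | step 14 | bis(triethylsilyl) ether of F2 | CC[Si](CC)(CC)OC[C@@H](O[Si](CC)(CC)CC)[C@H]1C(=C)C(=O)O[C@@H]1/C=C(\C)CC/C=C(\I)C2OCCO2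
F4 | step 14 | α-(triethylsilyloxy) aldehyde, silyl analogue of 22 | O=C[C@@H](O[Si](CC)(CC)CC)[C@H]1C(=C)C(=O)O[C@@H]1/C=C(\C)CC/C=C(\I)C2OCCO2
F5 | step 14 | 14,14-ethylenedioxy-9α-hydroxy-8β-(triethylsilyloxy)germacra-1(10),4,11(13)-trien-12,6α-olide | CC[Si](CC)(CC)O[C@H]1[C@H]2C(=C)C(=O)O[C@@H]2/C=C(\C)CC/C=C(/C3OCCO3)[C@@H]1O
F6 | step 14 | 9α-acetoxy-14,14-ethylenedioxy-8β-(triethylsilyloxy)germacra-1(10),4,11(13)-trien-12,6α-olide | CC[Si](CC)(CC)O[C@H]1[C@H]2C(=C)C(=O)O[C@@H]2/C=C(\C)CC/C=C(/C3OCCO3)[C@@H]1OC(C)=O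
F7 | step 9 | (2R,3S)-2-[(1E,5Z)-6-(1,3-dioxolan-2-yl)-6-iodo-2-methylhexa-1,5-dien-1-yl]-5-oxooxolane-3-carboxylic acid | OC(=O)[C@H]1CC(=O)O[C@@H]1/C=C(\C)CC/C=C(\I)C2OCCO2
F8 | step 9 | acid chloride of F7 | ClC(=O)[C@H]1CC(=O)O[C@@H]1/C=C(\C)CC/C=C(\I)C2OCCO2
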